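**Retrosynthetic overview**
1. Target 22 ⇒ two molecules of chloranthalactone A (21) by head-to-head [2+2] photodimerisation at C8=C9 (cyclobutane formed last).
2. 21 ⇒ ketone 17 + ethyl pyruvate (aldol, enol-lactonisation/dehydration builds the butenolide); 17 ⇒ ketone 15 (methylenation, ketal removal).
3. 15 ⇒ enynyl acetate 12 by Pt-catalysed cycloisomerisation (cyclopropane and cyclopentane in one step), then kinetic enolate protonation for C5-H.
4. 12 ⇒ ketone 10 ⇒ diene 8 ⇒ amide 6 ⇒ benzamide 4 by asymmetric Birch reduction–methylation: the arene becomes the six-membered ring, C10 is set, and the C5 and C8 carbonyls stay latent as enol ethers.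
5. Ring order: six-membered ring (from the arene) → cyclopropane + cyclopentane → butenolide → cyclobutane.

Assumption: names of tricyclic compounds use lindenane numbering (C1–C2–C3 cyclopropane with C2 = CH2, C4 carries C15, C5/C10 ring fusion, C14 = methyl on C10, C8–O–C12 lactone), and the (S)-auxiliary is the enantiomer that the chelated-enolate model predicts for the configuration drawn.

**Step 1**
Reactants: 1 2,5-dimethoxybenzoic acid; 2 (S)-2-(methoxymethyl)pyrrolidine
Product: 4 (2,5-dimethoxyphenyl)[(2S)-2-(methoxymethyl)pyrrolidin-1-yl]methanone, via acid chloride 3 (not isolated)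
Conditions: (COCl)2, cat. DMF, CH2Cl2, 0 → 23 °C; then 2, Et3N, CH2Cl2, 0 °C
Reagents that add atoms: none
Why: Acid chloride formation followed by amidation attaches the prolinol-ether auxiliary; no stereocentre is formed.

**Step 2**
Reactants: 4 benzamide
Product: 6 [(1R)-2,5-dimethoxy-1-methylcyclohexa-2,5-dien-1-yl][(2S)-2-(methoxymethyl)pyrrolidin-1-yl]methanone, via potassium amide enolate 5 (not isolated)
Conditions: K (2.2 equiv), t-BuOH (1 equiv), NH3/THF, –78 °C; piperylene; MeI, –78 → 23 °C
Reagents that add atoms: iodomethane, CI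
Why: Schultz-type asymmetric Birch reduction–alkylation: ipso/para reduction gives the chelated enolate 5 with both OMe groups left on sp2 carbons, and MeI enters on the face opposite the CH2OMe arm, setting the quaternary C10 centre (1R) with high dr.

**Step 3**
Reactants: 6 dienyl amide
Product: 7 (1R)-2,5-dimethoxy-1-methylcyclohexa-2,5-diene-1-carbaldehyde
Conditions: Cp2Zr(H)Cl (1.8 equiv), THF, 23 °C; SiO2/H2O work-up
Reagents that add atoms: none
Why: Schwartz-reagent reduction of a tertiary amide stops at the aldehyde (zirconated hemiaminal), releases the auxiliary and leaves the enol ethers and the non-enolisable quaternary centre untouched.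

**Step 4**
Reactants: 7 aldehyde
Product: 8 (3R)-3-ethenyl-1,4-dimethoxy-3-methylcyclohexa-1,4-diene
Conditions: Ph3PCH3Br, KHMDS, THF, 0 → 23 °C
Reagents that add atoms: methyltriphenylphosphonium bromide, C[P+](c1ccccc1)(c1ccccc1)c1ccccc1.[Br-]
Why: Wittig methylenation of a non-enolisable aldehyde gives the vinyl group (C1=C2); the stereocentre is untouched.

**Step 5**
Reactants: 8 bis-enol ether
Product: 10 (7S)-7-ethenyl-7-methyl-1,4-dioxaspiro[4.5]decan-8-one, via diketone 9 (not isolated)
Conditions: 1 M HCl, THF, 0 → 23 °C; then HOCH2CH2OH (1.1 equiv), PPTS, PhH, 80 °C (Dean–Stark)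
Reagents that add atoms: water, O; ethylene glycol, OCCO
Why: Enol-ether hydrolysis gives the 1,4-diketone, and selective mono-ketalisation takes the unhindered C8 carbonyl while the C5 carbonyl next to the quaternary carbon stays free.

**Step 6**
Reactants: 10 keto-ketal
Product: 12 (7S)-7-ethenyl-8-ethynyl-7-methyl-1,4-dioxaspiro[4.5]decan-8-yl acetate (both C8 epimers), via magnesium alkoxide 11 (not isolated)
Conditions: HC≡CMgBr (2 equiv), THF, 0 → 23 °C; then Ac2O, DMAP, 0 → 23 °C
Reagents that add atoms: ethynylmagnesium bromide, C#C[Mg]Br; acetic anhydride, CC(=O)OC(C)=O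
Why: Grignard 1,2-addition and in-situ O-acetylation give the 5-en-1-yn-3-yl acetate; the new carbinol centre need not be controlled because it becomes sp2 in step 7.

**Step 7**
Reactants: 12 enynyl acetate
Product: 15 (1R,3S,5R,10S)-8,8-ethylenedioxy-15-norlindenan-4-one (1αH, 3αH, 5αH; cyclopropane CH2 and C14 β), via enol acetate 13 (not isolated), via lithium enolate 14 (not isolated)
Conditions: PtCl2 (5 mol%), PhMe, 80 °C; then MeLi (2.2 equiv), THF, –78 → 0 °C; inverse quench into AcOH/THF, –78 °C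
Reagents that add atoms: none
Why: Ohloff–Rautenstrauch cycloisomerisation (1,2-acetoxy shift plus cyclopropanation of the vinyl group) forms cyclopentene and cyclopropane together with the CH2 on the C14-methyl face (H-1/H-3 cis by ring fusion), then MeLi frees enolate 14 and kinetic protonation from the face opposite C14 and the cyclopropane CH2 sets 5α-H (trans fusion).

**Step 8**
Reactants: 15 ketone
Product: 16 (1R,3S,5S,10S)-8,8-ethylenedioxylinden-4(15)-ene
Conditions: Cp2TiMe2 (3 equiv), PhMe/THF, 65 °C, dark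
Reagents that add atoms: dimethyltitanocene, C[Ti](C)(C1C=CC=C1)C1C=CC=C1
Why: Petasis methylenation is non-basic, so the hindered, epimerisable C4 ketone is converted to the exocyclic alkene without loss of the C5 configuration.

**Step 9**
Reactants: 16 methylene ketal
Product: 17 (1R,3S,5S,10S)-linden-4(15)-en-8-one
Conditions: 1 M HCl, THF, 23 °C
Reagents that add atoms: water, O
Why: Mild acid hydrolysis of the dioxolane frees the C8 ketone; no stereocentre is affected.

**Step 10**
Reactants: 17 ketone; 18 ethyl pyruvate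
Product: 21 chloranthalactone A, (1R,3S,5S,10S)-lindena-4(15),7(11),8-trien-12,8-olide, via lithium enolate 19 (not isolated), via aldol adduct 20 (not isolated)
Conditions: LDA (1.05 equiv), THF, –78 °C; 18; AcOH; then TsOH·H2O (cat.), PhH, 80 °C
Reagents that add atoms: none
Why: Kinetic deprotonation at C7 (C9 is neopentyl) and aldol addition to the pyruvate ketone, then acid-catalysed enol-lactonisation and dehydration give the γ-ylidene butenolide; the two transient centres (C7, C11) become sp2.

**Step 11**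
Reactants: 21 chloranthalactone A (2 equiv)
Product: 22 chloranthalactone F (target)
Conditions: hν (high-pressure Hg lamp, Pyrex), degassed hexane, 23 °C
Reagents that add atoms: none
Why: Known [2+2] photodimerisation of the C8=C9 enol-lactone bonds, head-to-head and on the α face of each molecule (anti to C14), which for one enantiomer gives the C2-symmetric cyclobutane with C8, C9, C8′, C9′ as in the target.

**Compound list**
1 | 2,5-dimethoxybenzoic acid | COc1ccc(OC)c(c1)C(=O)O | starting material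
2 | (S)-2-(methoxymethyl)pyrrolidine | COC[C@@H]1CCCN1 | starting material
3 | 2,5-dimethoxybenzoyl chloride | COc1ccc(OC)c(c1)C(Cl)=O | intermediate
4 | (2,5-dimethoxyphenyl)[(2S)-2-(methoxymethyl)pyrrolidin-1-yl]methanone | COC[C@@H]1CCCN1C(=O)c1cc(OC)ccc1OC | intermediate
5 | potassium amide enolate of the 1,4-dihydrobenzamide | COC[C@@H]1CCCN1C([O-])=C1C=C(OC)CC=C1OC.[K+] | intermediate
6 | [(1R)-2,5-dimethoxy-1-methylcyclohexa-2,5-dien-1-yl][(2S)-2-(methoxymethyl)pyrrolidin-1-yl]methanone | COC[C@@H]1CCCN1C(=O)[C@@]1(C)C(OC)=CCC(OC)=C1 | intermediate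
7 | (1R)-2,5-dimethoxy-1-methylcyclohexa-2,5-diene-1-carbaldehyde | O=C[C@@]1(C)C(OC)=CCC(OC)=C1 | intermediate
8 | (3R)-3-ethenyl-1,4-dimethoxy-3-methylcyclohexa-1,4-diene | C=C[C@@]1(C)C(OC)=CCC(OC)=C1 | intermediate
9 | (2S)-2-ethenyl-2-methylcyclohexane-1,4-dione | C=C[C@@]1(C)C(=O)CCC(=O)C1 | intermediate
10 | (7S)-7-ethenyl-7-methyl-1,4-dioxaspiro[4.5]decan-8-one | C=C[C@@]1(C)C(=O)CCC2(OCCO2)C1 | intermediate
11 | bromomagnesium (7S)-7-ethenyl-8-ethynyl-7-methyl-1,4-dioxaspiro[4.5]decan-8-olate | C=C[C@@]1(C)C(O[Mg]Br)(C#C)CCC2(OCCO2)C1 | intermediate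
12 | (7S)-7-ethenyl-8-ethynyl-7-methyl-1,4-dioxaspiro[4.5]decan-8-yl acetate (C8 epimers) | C=C[C@@]1(C)C(OC(C)=O)(C#C)CCC2(OCCO2)C1 | intermediate
13 | (1R,3S,10S)-8,8-ethylenedioxy-15-norlinden-4-en-4-yl acetate | CC(=O)OC1=C2CCC3(OCCO3)C[C@@]2(C)[C@@H]2C[C@H]12 | intermediate
14 | lithium (1R,3S,10S)-8,8-ethylenedioxy-15-norlinden-4-en-4-olate | [Li+].[O-]C1=C2CCC3(OCCO3)C[C@@]2(C)[C@@H]2C[C@H]12 | intermediate
15 | (1R,3S,5R,10S)-8,8-ethylenedioxy-15-norlindenan-4-one | O=C1[C@@H]2CCC3(OCCO3)C[C@@]2(C)[C@@H]2C[C@H]12 | intermediate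
16 | (1R,3S,5S,10S)-8,8-ethylenedioxylinden-4(15)-ene | C=C1[C@@H]2CCC3(OCCO3)C[C@@]2(C)[C@@H]2C[C@H]12 | intermediate
17 | (1R,3S,5S,10S)-linden-4(15)-en-8-one | C=C1[C@@H]2CCC(=O)C[C@@]2(C)[C@@H]2C[C@H]12 | intermediate
18 | ethyl pyruvate | CCOC(=O)C(C)=O | starting material
19 | lithium (1R,3S,5S,10S)-lindena-4(15),7-dien-8-olate | C=C1[C@@H]2CC=C([O-])C[C@@]2(C)[C@@H]2C[C@H]12.[Li+] | intermediate
20 | ethyl 2-hydroxy-2-[(1R,3S,5S,10S)-8-oxolinden-4(15)-en-7-yl]propanoate (C7, C11 epimers) | C=C1[C@@H]2CC(C(C)(O)C(=O)OCC)C(=O)C[C@@]2(C)[C@@H]2C[C@H]12 | intermediate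
21 | chloranthalactone A | C=C1[C@H]2C[C@H]2[C@@]2(C)[C@H]1CC1=C(C)C(=O)OC1=C2 | intermediate
22 | chloranthalactone F | C=C1[C@H]2C[C@H]2[C@@]2(C)[C@H]1CC1=C(C)C(=O)O[C@]13[C@H]2[C@H]1[C@@]2(C)[C@@H]4C[C@@H]4C(=C)[C@@H]2CC2=C(C)C(=O)O[C@@]213 | target

**Totals**
Total steps: 11. Longest linear sequence: 11 (1 → 22).

**Steps most likely to fail**

Step 7. The risks are the face on which the cyclopropane forms (the two faces of the vinyl group differ only by C14 versus the C9 ring bond), ionisation of the tertiary acetate, and the kinetic protonation at C5. Fallback: set out from 10. Wittig reaction with Ph3P=CHOMe gives the enol ether (7S)-7-ethenyl-8-(methoxymethylidene)-7-methyl-1,4-dioxaspiro[4.5]decane F2. Hg(OAc)2/KI hydrolysis and K2CO3/MeOH equilibration give the aldehyde (7S,8R)-7-ethenyl-7-methyl-1,4-dioxaspiro[4.5]decane-8-carbaldehyde F3, with CHO trans to vinyl, separated from its epimer. Me3S+ I–/n-BuLi gives the epoxide (7S,8R)-7-ethenyl-7-methyl-8-[(2S)-oxiran-2-yl]-1,4-dioxaspiro[4.5]decane F4. LiTMP then effects Hodgson cyclopropanation of the vinyl group by the α-lithiated epoxide on a ring whose two arms are already trans, giving the alcohol (1R,3S,4R,5R,10S)-8,8-ethylenedioxy-15-norlindenan-4-ol F5 with OH trans to the cyclopropane. Dess–Martin oxidation comes back to the route at 15.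

Step 3. The amide is tertiary and sits on a quaternary carbon, so Schwartz reduction may be slow or incomplete. Fallback: set out from 6. LiH2N·BH3 in THF reduces the amide fully to the primary alcohol [(1S)-2,5-dimethoxy-1-methylcyclohexa-2,5-dien-1-yl]methanol F1. Pyridine-buffered Dess–Martin oxidation comes back at 7.

Step 8. The ketone is hindered, and any enolisation towards C5 would give the cis-fused isomer, which is probably the more stable one. Fallback: set out from 12. Run the Pt cyclisation and MeLi cleavage as in step 7, but trap enolate 14 with PhNTf2 to give the enol triflate (1R,3S,10S)-8,8-ethylenedioxy-15-norlinden-4-en-4-yl trifluoromethanesulfonate F6. Pd(PPh3)4/Me3SiCH2MgCl coupling gives the allylsilane (1R,3S,10S)-8,8-ethylenedioxy-15-(trimethylsilyl)linden-4-ene F7. 1 M HCl/THF then causes protodesilylation with allylic transposition (proton to C5 from the α face, exocyclic C4=C15 formed) and ketal hydrolysis. This comes back at 17 without a free C4 ketone.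

**Further compounds**
F1 | step 3 | [(1S)-2,5-dimethoxy-1-methylcyclohexa-2,5-dien-1-yl]methanol | OC[C@@]1(C)C(OC)=CCC(OC)=C1
F2 | step 7 | (7S)-7-ethenyl-8-(methoxymethylidene)-7-methyl-1,4-dioxaspiro[4.5]decane | C=C[C@@]1(C)C(=COC)CCC2(OCCO2)C1
F3 | step 7 | (7S,8R)-7-ethenyl-7-methyl-1,4-dioxaspiro[4.5]decane-8-carbaldehyde | C=C[C@@]1(C)[C@H](C=O)CCC2(OCCO2)C1
F4 | step 7 | (7S,8R)-7-ethenyl-7-methyl-8-[(2S)-oxiran-2-yl]-1,4-dioxaspiro[4.5]decane | C=C[C@@]1(C)[C@H]([C@H]2CO2)CCC3(OCCO3)C1
F5 | step 7 | (1R,3S,4R,5R,10S)-8,8-ethylenedioxy-15-norlindenan-4-ol | O[C@H]1[C@@H]2CCC3(OCCO3)C[C@@]2(C)[C@@H]2C[C@H]12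
F6 | step 8 | (1R,3S,10S)-8,8-ethylenedioxy-15-norlinden-4-en-4-yl trifluoromethanesulfonate | O=S(=O)(OC1=C2CCC3(OCCO3)C[C@@]2(C)[C@@H]2C[C@H]12)C(F)(F)F
F7 | step 8 | (1R,3S,10S)-8,8-ethylenedioxy-15-(trimethylsilyl)linden-4-ene | C[Si](C)(C)CC1=C2CCC3(OCCO3)C[C@@]2(C)[C@@H]2C[C@H]12
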